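A direct plan would build the C6–C7–C8 stereotriad on an open chain, by an auxiliary-controlled syn-aldol (adduct A1) followed by a hydroxyl-directed 1,3-anti reduction. It would then close the ten-membered ring at C2–C3 by intramolecular alkylation of the allylic sulfone anion of bromo sulfone A2, giving ring sulfone A3 for desulfonylation and acylation. Its weakest steps would be:
- the sulfone ring closure, because a strained E,E-cyclodeca-1,5-diene would have to form from a flexible chain at high dilution against elimination and γ-alkylation;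
- the reductive desulfonylation, because the allyl intermediate could shift or isomerise the C1=C10 alkene;
- the relay of protecting-group and leaving-group exchanges on the chain, which would add some eight steps without adding complexity.

The new route would make the ring by contraction instead of closure. The target contains the homoallylic-alcohol retron C6(OH)–C7–C11 (the C7 isopropyl as a reduced isopropenyl group) inside the cyclodecadiene. Disconnecting C6–C7, the bond that the terpene cyclase forms, leads to the 13-membered diallylic ether 21, in which the ether oxygen links C6 and C12. Its transannular [2,3]-Wittig rearrangement would form the C6–C7 bond, the ten-membered ring and the C6 and C7 stereocentres at once, both relayed from the single auxiliary-set C8 centre and the Z alkene. Both E ring alkenes would come unchanged from geranyl acetate, so no sulfone ring closure, desulfonylation or chain protecting-group relay would remain.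

Key step: step 13

Remark on numbering: germacrane numbering is used for ring and chain atoms alike (ring C1–C10; methyls on C4 and C10; free OH on C6; isopropyl C11–C13 on C7; ester oxygen on C8). TBS = tert-butyldimethylsilyl, TES = triethylsilyl.

Step 1
Reactants: 1 geranyl acetate, (2E)-3,7-dimethylocta-2,6-dien-1-yl acetate
Product: 2 (2E,6E)-8-hydroxy-3,7-dimethylocta-2,6-dien-1-yl acetate
Conditions: SeO2 (0.3 equiv), t-BuOOH (3 equiv), salicylic acid (0.1 equiv), CH2Cl2, rt
Reagents that add atoms: tert-butyl hydroperoxide, CC(C)(C)OO (terminal source of the new oxygen, passed on through selenium dioxide, O=[Se]=O)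
Why: The selenium dioxide allylic oxidation (ene reaction, then [2,3]-sigmatropic shift) should hydroxylate only the (E)-methyl group of the electron-rich terminal alkene, which gives the future C9 handle and leaves the deactivated allylic acetate alkene alone.

Step 2
Reactants: 2 (2E,6E)-8-hydroxy-3,7-dimethylocta-2,6-dien-1-yl acetate
Product: 3 (2E,6E)-8-iodo-3,7-dimethylocta-2,6-dien-1-yl acetate
Conditions: PPh3, I2, imidazole, CH2Cl2, 0 °C, dark; used at once
Reagents that add atoms: iodine, II
Why: Appel-type iodination should replace the primary allylic hydroxyl by SN2 on the alkoxyphosphonium ion without allylic transposition, giving a reactive electrophile for the enolate alkylation.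

Step 3
Reactants: 4 glycolic acid
Product: 6 [(tert-butyldimethylsilyl)oxy]acetic acid, via bis-silylated glycolate 5 (not isolated)
Conditions: TBSCl (2.2 equiv), imidazole, DMF, rt; AcOH/THF/H2O, 0 °C
Reagents that add atoms: tert-butyl(chloro)dimethylsilane, CC(C)(C)[Si](C)(C)Cl
Why: Exhaustive silylation followed by mild hydrolysis of the labile silyl ester should leave the hydroxyl protected and the acid free.

Step 4
Reactants: 6 [(tert-butyldimethylsilyl)oxy]acetic acid; 7 (4R)-4-benzyl-1,3-oxazolidin-2-one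
Product: 9 (4R)-4-benzyl-3-{[(tert-butyldimethylsilyl)oxy]acetyl}-1,3-oxazolidin-2-one, via mixed pivalic anhydride 8 (not isolated)
Conditions: PivCl, Et3N, THF, −20 °C; 7, LiCl, −20 °C to rt
Reagents that add atoms: none
Why: N-acylation of the oxazolidinone by the mixed pivalic anhydride (attack at the less hindered carbonyl) should attach the glycolyl unit, the future C7 and C8 with O8, to the chiral auxiliary.

Step 5
Reactants: 9 (4R)-4-benzyl-3-{[(tert-butyldimethylsilyl)oxy]acetyl}-1,3-oxazolidin-2-one; 3 (2E,6E)-8-iodo-3,7-dimethylocta-2,6-dien-1-yl acetate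
Product: 11 (2E,6E,9S)-10-[(4R)-4-benzyl-2-oxo-1,3-oxazolidin-3-yl]-9-(TBS-oxy)-3,7-dimethyl-10-oxodeca-2,6-dien-1-yl acetate, via sodium (Z)-enolate 10 (not isolated)
Conditions: 9 (1.3 equiv), NaN(SiMe3)2, THF, −78 °C; 3, −78 to −45 °C
Reagents that add atoms: none
Why: In this Evans asymmetric alkylation the chelated sodium (Z)-enolate of the glycolyl imide should be attacked by the allylic iodide on the face opposite the benzyl group, which forms the C8–C9 bond and sets C8 (S), the only stereocentre of the route that is not relayed.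

Step 6
Reactants: 11 the alkylated imide
Product: 12 (2E,6E,9S)-9-(TBS-oxy)-10-hydroxy-3,7-dimethyldeca-2,6-dien-1-yl acetate
Conditions: NaBH4, THF/H2O (3:1), 0 °C to rt
Reagents that add atoms: none
Why: Borohydride reduction of the activated imide carbonyl should release the auxiliary and give the primary alcohol, while the far less electrophilic allylic acetate and the silyl ether are left.

Step 7
Reactants: 12 the primary alcohol
Product: 13 (2E,6E,9S)-9-(TBS-oxy)-3,7-dimethyl-10-oxodeca-2,6-dien-1-yl acetate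
Conditions: Dess–Martin periodinane, pyridine, CH2Cl2, 0 °C; used crude
Reagents that add atoms: none
Why: Buffered Dess–Martin oxidation should give the α-silyloxy aldehyde without epimerising C8.

Step 8
Reactants: 13 the α-silyloxy aldehyde; 14 ethyl 2-[bis(2,2,2-trifluoroethoxy)phosphoryl]propanoate
Product: 16 ethyl (2Z,4S,6E,10E)-12-(acetyloxy)-4-(TBS-oxy)-2,6,10-trimethyldodeca-2,6,10-trienoate, via potassium phosphonate anion 15 (not isolated)
Conditions: 14, KN(SiMe3)2, 18-crown-6, THF, −78 °C; 13, −78 °C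
Reagents that add atoms: none
Why: In this Still–Gennari olefination the electron-poor phosphonate with a dissociated potassium counter-ion should eliminate from the kinetic adduct faster than it equilibrates, giving the Z-trisubstituted enoate (future C7=C11 with C12 cis to C8) on which the C6 configuration later depends.

Step 9
Reactants: 16 the acetoxy Z-enoate
Product: 17 ethyl (2Z,4S,6E,10E)-4-(TBS-oxy)-12-hydroxy-2,6,10-trimethyldodeca-2,6,10-trienoate
Conditions: K2CO3 (0.3 equiv), EtOH, 0 °C to rt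
Reagents that add atoms: none
Why: Base-catalysed ethanolysis should remove the primary allylic acetate, while the conjugated ethyl ester only exchanges with the solvent and the secondary TBS ether is stable.

Step 10
Reactants: 17 the hydroxy ester
Product: 18 ethyl (2Z,4S,6E,10E)-4-(TBS-oxy)-12-chloro-2,6,10-trimethyldodeca-2,6,10-trienoate
Conditions: N-chlorosuccinimide, Me2S, CH2Cl2, −40 to 0 °C
Reagents that add atoms: N-chlorosuccinimide, ClN1C(=O)CCC1=O
Why: Corey–Kim chlorination should convert the primary allylic alcohol (C6) into the chloride by SN2 on the alkoxysulfonium ion without allylic transposition or change of the C4=C5 geometry.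

Step 11
Reactants: 18 the chloro ester
Product: 19 (2Z,4S,6E,10E)-4-(TBS-oxy)-12-chloro-2,6,10-trimethyldodeca-2,6,10-trien-1-ol
Conditions: i-Bu2AlH (2.5 equiv), CH2Cl2, −78 °C; Rochelle salt
Reagents that add atoms: none
Why: Low-temperature aluminium hydride 1,2-reduction should take the enoate to the Z-allylic alcohol (C12–OH) and leave the allylic chloride untouched.

Step 12
Reactants: 19 the chloro alcohol
Product: 21 (3Z,5S,7E,11E)-5-(TBS-oxy)-3,7,11-trimethyl-1-oxacyclotrideca-3,7,11-triene, via sodium alkoxide 20 (not isolated)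
Conditions: NaH (5 equiv), Bu4NI (0.1 equiv), THF, 45 °C, syringe-pump addition (final 2 mM)
Reagents that add atoms: none
Why: Intramolecular Williamson etherification at high dilution (SN2 of the primary alkoxide on the primary allylic chloride, iodide-assisted) should close the 13-membered ether, helped by the three trisubstituted alkenes that restrict the chain.

Step 13
Reactants: 21 the 13-membered diallylic ether
Product: 24 (1S,2E,6E,9S,10S)-9-(TBS-oxy)-3,7-dimethyl-10-(prop-1-en-2-yl)cyclodeca-2,6-dien-1-ol, via C6-lithiated ether 22 (not isolated), via lithium alkoxide 23 (not isolated)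
Conditions: n-BuLi (3 equiv), THF, −78 to −30 °C; AcOH/THF, −78 °C
Reagents that add atoms: none
Why: n-BuLi should remove a proton from the less hindered O–CH2 group (C6, next to the C5–H carbon) and not from C12 (next to the methyl-bearing C11 and shielded by the cis C8–OSi group), and the α-oxy allyllithium 22 should add through the five-membered envelope of a [2,3]-Wittig shift to C7 while the O–C12 bond breaks and C11=C12 becomes the isopropenyl alkene. The closest known reaction type is the transannular [2,3]-Wittig ring contraction of farnesol-derived 13-membered diallylic ethers to ten-membered germacrane alcohols. The ten-membered ring is closed by this contraction (C6–C7 bond formation inside the 13-membered ring, with the oxygen and C12 leaving the ring), so both E ring alkenes (C1=C10, C4=C5) are spectators and keep their geometry. C7 is controlled by the auxiliary-set C8 centre: allylic 1,3-strain in the Z alkene holds C8–H in the alkene plane, and the carbanion, tethered through C9, should attack the face anti to the C8–O bond, which places the side chain syn to O8. C6 is controlled by the Z geometry of C7=C11: with the C5 vinyl group exo on the envelope, a Z allyl unit gives the syn [2,3] product, that is O6 anti to the side chain across C6–C7, as in the target. The step needs regioselective lithiation and one alkene face; the substitution pattern at C6 versus C12 and the single C8 stereocentre with its bulky silyl ether should secure them, and the low temperature should suppress the [1,2]-shift.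

Step 14
Reactants: 24 the isopropenyl dienol
Product: 25 (1S,2E,6E,9S,10S)-9-(TBS-oxy)-3,7-dimethyl-10-(propan-2-yl)cyclodeca-2,6-dien-1-ol
Conditions: H2 (1 atm), RhCl(PPh3)3 (10 mol%), benzene, rt
Reagents that add atoms: none
Why: Homogeneous hydrogenation with RhCl(PPh3)3 discriminates by alkene substitution, so the 1,1-disubstituted isopropenyl group should be reduced to the isopropyl group (no new stereocentre) while the two trisubstituted ring alkenes remain.

Step 15
Reactants: 25 the ring alcohol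
Product: 26 (1S,2E,6E,9S,10S)-9-(TBS-oxy)-3,7-dimethyl-10-(propan-2-yl)cyclodeca-2,6-dien-1-yl prop-2-en-1-yl carbonate
Conditions: allyl chloroformate, pyridine, DMAP (cat.), CH2Cl2, 0 °C to rt
Reagents that add atoms: allyl chloroformate, C=CCOC(=O)Cl
Why: Acylation of the only free hydroxyl (O6) as its allyl carbonate gives a mask that survives fluoride, keeps O6 distinct from O8 and is removed at the end under neutral palladium catalysis.

Step 16
Reactants: 26 the silyl ether carbonate
Product: 27 (1S,2E,6E,9S,10R)-9-hydroxy-3,7-dimethyl-10-(propan-2-yl)cyclodeca-2,6-dien-1-yl prop-2-en-1-yl carbonate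
Conditions: HF·pyridine, pyridine, THF, 0 °C to rt
Reagents that add atoms: none
Why: Pyridine-buffered fluoride desilylation should free O8 without base-induced migration of the carbonate from O6 to O8 and without acid-induced transannular cyclisation of the 1,5-diene.

Step 17
Reactants: 27 the hydroxy carbonate; 28 (2E)-3-[4-(acetyloxy)phenyl]prop-2-enoic acid
Product: 29 (1S,3E,7E,9S,10R)-9-{[(prop-2-en-1-yloxy)carbonyl]oxy}-3,7-dimethyl-10-(propan-2-yl)cyclodeca-3,7-dien-1-yl (2E)-3-[4-(acetyloxy)phenyl]prop-2-enoate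
Conditions: EDC·HCl [N-(3-dimethylaminopropyl)-N′-ethylcarbodiimide hydrochloride], DMAP, CH2Cl2, 0 °C to rt
Reagents that add atoms: none
Why: Carbodiimide/DMAP (Steglich-type) esterification should acylate the only free hydroxyl (O8) with retention at C8 under near-neutral conditions that the diene and the carbonate tolerate.

Step 18
Reactants: 29 the doubly masked ester
Product: 30 (1S,3E,7E,9S,10S)-9-hydroxy-3,7-dimethyl-10-(propan-2-yl)cyclodeca-3,7-dien-1-yl (2E)-3-(4-hydroxyphenyl)prop-2-enoate (CNP0178839.1)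
Conditions: Pd(PPh3)4 (5 mol%), pyrrolidine (5 equiv), CH2Cl2, 0 °C to rt
Reagents that add atoms: none
Why: Zerovalent palladium should ionise the unhindered allyl–O bond of the carbonate (Tsuji–Trost deallylation, with loss of CO2 and trapping of the allyl group by pyrrolidine) rather than the hindered ring C6–O bond, and the same amine should cleave the phenolic acetate by aminolysis much faster than the hindered conjugated ester, so both masks fall without alkoxide base that could move the ester from O8 to O6.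

## Compound list

1 | geranyl acetate, (2E)-3,7-dimethylocta-2,6-dien-1-yl acetate | CC(C)=CCC/C(C)=C/COC(C)=O | starting material
2 | (2E,6E)-8-hydroxy-3,7-dimethylocta-2,6-dien-1-yl acetate | OC/C(C)=C/CC/C(C)=C/COC(C)=O | intermediate
3 | (2E,6E)-8-iodo-3,7-dimethylocta-2,6-dien-1-yl acetate | IC/C(C)=C/CC/C(C)=C/COC(C)=O | intermediate
4 | glycolic acid | OCC(O)=O | starting material
5 | tert-butyldimethylsilyl [(tert-butyldimethylsilyl)oxy]acetate | CC(C)(C)[Si](C)(C)OCC(=O)O[Si](C)(C)C(C)(C)C | intermediate (not isolated)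
6 | [(tert-butyldimethylsilyl)oxy]acetic acid | CC(C)(C)[Si](C)(C)OCC(O)=O | intermediate
7 | (4R)-4-benzyl-1,3-oxazolidin-2-one | O=C1N[C@H](Cc2ccccc2)CO1 | starting material
8 | [(tert-butyldimethylsilyl)oxy]acetic 2,2-dimethylpropanoic anhydride | CC(C)(C)[Si](C)(C)OCC(=O)OC(=O)C(C)(C)C | intermediate (not isolated)
9 | (4R)-4-benzyl-3-{[(tert-butyldimethylsilyl)oxy]acetyl}-1,3-oxazolidin-2-one | CC(C)(C)[Si](C)(C)OCC(=O)N1[C@H](Cc2ccccc2)COC1=O | intermediate
10 | sodium (1Z)-1-[(4R)-4-benzyl-2-oxo-1,3-oxazolidin-3-yl]-2-(TBS-oxy)ethen-1-olate | [Na+].[O-]/C(=C\O[Si](C)(C)C(C)(C)C)N1[C@H](Cc2ccccc2)COC1=O | intermediate (not isolated)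
11 | (2E,6E,9S)-10-[(4R)-4-benzyl-2-oxo-1,3-oxazolidin-3-yl]-9-(TBS-oxy)-3,7-dimethyl-10-oxodeca-2,6-dien-1-yl acetate | CC(=O)OC/C=C(C)/CC/C=C(C)/C[C@H](O[Si](C)(C)C(C)(C)C)C(=O)N1[C@H](Cc2ccccc2)COC1=O | intermediate
12 | (2E,6E,9S)-9-(TBS-oxy)-10-hydroxy-3,7-dimethyldeca-2,6-dien-1-yl acetate | CC(=O)OC/C=C(C)/CC/C=C(C)/C[C@H](O[Si](C)(C)C(C)(C)C)CO | intermediate
13 | (2E,6E,9S)-9-(TBS-oxy)-3,7-dimethyl-10-oxodeca-2,6-dien-1-yl acetate | CC(=O)OC/C=C(C)/CC/C=C(C)/C[C@H](O[Si](C)(C)C(C)(C)C)C=O | intermediate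
14 | ethyl 2-[bis(2,2,2-trifluoroethoxy)phosphoryl]propanoate | CCOC(=O)C(C)P(=O)(OCC(F)(F)F)OCC(F)(F)F | starting material
15 | potassium 1-ethoxy-1-oxo-2-[bis(2,2,2-trifluoroethoxy)phosphoryl]propan-2-ide | [K+].CCOC(=O)[C-](C)P(=O)(OCC(F)(F)F)OCC(F)(F)F | intermediate (not isolated)
16 | ethyl (2Z,4S,6E,10E)-12-(acetyloxy)-4-(TBS-oxy)-2,6,10-trimethyldodeca-2,6,10-trienoate | CC(=O)OC/C=C(C)/CC/C=C(C)/C[C@H](O[Si](C)(C)C(C)(C)C)/C=C(C)\C(=O)OCC | intermediate
17 | ethyl (2Z,4S,6E,10E)-4-(TBS-oxy)-12-hydroxy-2,6,10-trimethyldodeca-2,6,10-trienoate | OC/C=C(C)/CC/C=C(C)/C[C@H](O[Si](C)(C)C(C)(C)C)/C=C(C)\C(=O)OCC | intermediate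
18 | ethyl (2Z,4S,6E,10E)-4-(TBS-oxy)-12-chloro-2,6,10-trimethyldodeca-2,6,10-trienoate | ClC/C=C(C)/CC/C=C(C)/C[C@H](O[Si](C)(C)C(C)(C)C)/C=C(C)\C(=O)OCC | intermediate
19 | (2Z,4S,6E,10E)-4-(TBS-oxy)-12-chloro-2,6,10-trimethyldodeca-2,6,10-trien-1-ol | ClC/C=C(C)/CC/C=C(C)/C[C@H](O[Si](C)(C)C(C)(C)C)/C=C(C)\CO | intermediate
20 | sodium (2Z,4S,6E,10E)-4-(TBS-oxy)-12-chloro-2,6,10-trimethyldodeca-2,6,10-trien-1-olate | [Na+].ClC/C=C(C)/CC/C=C(C)/C[C@H](O[Si](C)(C)C(C)(C)C)/C=C(C)\C[O-] | intermediate (not isolated)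
21 | (3Z,5S,7E,11E)-5-(TBS-oxy)-3,7,11-trimethyl-1-oxacyclotrideca-3,7,11-triene | C/C1=C\COC/C(C)=C\[C@@H](O[Si](C)(C)C(C)(C)C)C/C(C)=C/CC1 | intermediate
22 | [(3Z,5S,7E,11E)-5-(TBS-oxy)-3,7,11-trimethyl-1-oxacyclotrideca-3,7,11-trien-13-yl]lithium | [Li]C1/C=C(C)/CC/C=C(C)/C[C@H](O[Si](C)(C)C(C)(C)C)/C=C(C)\CO1 | intermediate (not isolated)
23 | lithium (1S,2E,6E,9S,10S)-9-(TBS-oxy)-3,7-dimethyl-10-(prop-1-en-2-yl)cyclodeca-2,6-dien-1-olate | [Li+].C/C1=C\[C@H]([O-])[C@H](C(C)=C)[C@@H](O[Si](C)(C)C(C)(C)C)C/C(C)=C/CC1 | intermediate (not isolated)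
24 | (1S,2E,6E,9S,10S)-9-(TBS-oxy)-3,7-dimethyl-10-(prop-1-en-2-yl)cyclodeca-2,6-dien-1-ol | C/C1=C\[C@H](O)[C@H](C(C)=C)[C@@H](O[Si](C)(C)C(C)(C)C)C/C(C)=C/CC1 | intermediate
25 | (1S,2E,6E,9S,10S)-9-(TBS-oxy)-3,7-dimethyl-10-(propan-2-yl)cyclodeca-2,6-dien-1-ol | C/C1=C\[C@H](O)[C@H](C(C)C)[C@@H](O[Si](C)(C)C(C)(C)C)C/C(C)=C/CC1 | intermediate
26 | (1S,2E,6E,9S,10S)-9-(TBS-oxy)-3,7-dimethyl-10-(propan-2-yl)cyclodeca-2,6-dien-1-yl prop-2-en-1-yl carbonate | C/C1=C\[C@H](OC(=O)OCC=C)[C@H](C(C)C)[C@@H](O[Si](C)(C)C(C)(C)C)C/C(C)=C/CC1 | intermediate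
27 | (1S,2E,6E,9S,10R)-9-hydroxy-3,7-dimethyl-10-(propan-2-yl)cyclodeca-2,6-dien-1-yl prop-2-en-1-yl carbonate | C/C1=C\[C@H](OC(=O)OCC=C)[C@H](C(C)C)[C@@H](O)C/C(C)=C/CC1 | intermediate
28 | (2E)-3-[4-(acetyloxy)phenyl]prop-2-enoic acid | CC(=O)Oc1ccc(/C=C/C(O)=O)cc1 | starting material
29 | (1S,3E,7E,9S,10R)-9-{[(prop-2-en-1-yloxy)carbonyl]oxy}-3,7-dimethyl-10-(propan-2-yl)cyclodeca-3,7-dien-1-yl (2E)-3-[4-(acetyloxy)phenyl]prop-2-enoate | C/C1=C\[C@H](OC(=O)OCC=C)[C@H](C(C)C)[C@@H](OC(=O)/C=C/c2ccc(OC(C)=O)cc2)C/C(C)=C/CC1 | intermediate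
30 | (1S,3E,7E,9S,10S)-9-hydroxy-3,7-dimethyl-10-(propan-2-yl)cyclodeca-3,7-dien-1-yl (2E)-3-(4-hydroxyphenyl)prop-2-enoate (CNP0178839.1) | C/C1=C\[C@H](O)[C@H](C(C)C)[C@@H](OC(=O)/C=C/c2ccc(O)cc2)C/C(C)=C/CC1 | target

Total step count: 18. Longest linear sequence: 16 (steps 1, 2 and 5–18; equally 3–18).

The three steps most likely to fail:

1. Step 13 (key ring contraction). Lithiation could occur at C12 instead of C6, the carbanion could attack the wrong face of the C7=C11 alkene, or the [1,2]-shift or an anionic oxy-Cope rearrangement of the lithium alkoxide could compete on warming. The fallback would close the same C6–C7 bond by a chromium-mediated allylation of an open chain. Chloro alcohol 19 would be oxidised at the allylic chloride with 4-methylmorpholine N-oxide (MeCN, rt) to (2E,6E,9S,10Z)-9-(TBS-oxy)-12-hydroxy-3,7,11-trimethyldodeca-2,6,10-trienal F1. CBr4/PPh3 would convert this into (2E,6E,9S,10Z)-12-bromo-9-(TBS-oxy)-3,7,11-trimethyldodeca-2,6,10-trienal F2, which would be cyclised with CrCl2 (THF, high dilution). Because the allylchromium chair would be expected to favour the C6 epimer, (1R,2E,6E,9S,10S)-9-(TBS-oxy)-3,7-dimethyl-10-(prop-1-en-2-yl)cyclodeca-2,6-dien-1-ol F3, this would be oxidised (Dess–Martin periodinane) to (2E,6E,9S,10R)-9-(TBS-oxy)-3,7-dimethyl-10-(prop-1-en-2-yl)cyclodeca-2,6-dien-1-one F4 and reduced at once (NaBH4, CeCl3) from the peripheral face, coming back to the route at 24.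

2. Step 12 (macrocyclic etherification). Intermolecular etherification, loss of HCl from the prenyl-type chloride, or transfer of the silyl group to the alkoxide held close by the Z alkene could take over. The fallback would close the other C–O bond of the ether, with the alkoxide remote from the silyl ether. Hydroxy ester 17 would be silylated (TESCl, imidazole) to ethyl (2Z,4S,6E,10E)-4-(TBS-oxy)-2,6,10-trimethyl-12-(TES-oxy)dodeca-2,6,10-trienoate F5 and reduced (i-Bu2AlH) to (2Z,4S,6E,10E)-4-(TBS-oxy)-2,6,10-trimethyl-12-(TES-oxy)dodeca-2,6,10-trien-1-ol F6. MsCl/LiCl/2,4,6-collidine would give tert-butyl{[(2Z,4S,6E,10E)-1-chloro-2,6,10-trimethyl-12-(TES-oxy)dodeca-2,6,10-trien-4-yl]oxy}dimethylsilane F7, and the primary TES ether would be removed (pyridinium p-toluenesulfonate, MeOH, 0 °C) to (2E,6E,9S,10Z)-9-(TBS-oxy)-12-chloro-3,7,11-trimethyldodeca-2,6,10-trien-1-ol F8. NaH at high dilution would then come back to the route at 21.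

3. Step 14 (chemoselective hydrogenation). The crowded isopropenyl group could fail to bind to rhodium, or a ring alkene could be reduced or isomerised on forcing. The fallback would set out from 24 and use a metal-free diimide transfer reduction (2-nitrobenzenesulfonohydrazide, Et3N, CH2Cl2, rt), which needs no coordination site and selects by substitution degree alone. It would come back at 25 and would make no new compound (F0).

Further compounds

F1 | step 13 | (2E,6E,9S,10Z)-9-(TBS-oxy)-12-hydroxy-3,7,11-trimethyldodeca-2,6,10-trienal | O=C/C=C(C)/CC/C=C(C)/C[C@H](O[Si](C)(C)C(C)(C)C)/C=C(C)\CO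
F2 | step 13 | (2E,6E,9S,10Z)-12-bromo-9-(TBS-oxy)-3,7,11-trimethyldodeca-2,6,10-trienal | O=C/C=C(C)/CC/C=C(C)/C[C@H](O[Si](C)(C)C(C)(C)C)/C=C(C)\CBr
F3 | step 13 | (1R,2E,6E,9S,10S)-9-(TBS-oxy)-3,7-dimethyl-10-(prop-1-en-2-yl)cyclodeca-2,6-dien-1-ol | C/C1=C\[C@@H](O)[C@H](C(C)=C)[C@@H](O[Si](C)(C)C(C)(C)C)C/C(C)=C/CC1
F4 | step 13 | (2E,6E,9S,10R)-9-(TBS-oxy)-3,7-dimethyl-10-(prop-1-en-2-yl)cyclodeca-2,6-dien-1-one | C/C1=C\C(=O)[C@H](C(C)=C)[C@@H](O[Si](C)(C)C(C)(C)C)C/C(C)=C/CC1
F5 | step 12 | ethyl (2Z,4S,6E,10E)-4-(TBS-oxy)-2,6,10-trimethyl-12-(TES-oxy)dodeca-2,6,10-trienoate | CC[Si](CC)(CC)OC/C=C(C)/CC/C=C(C)/C[C@H](O[Si](C)(C)C(C)(C)C)/C=C(C)\C(=O)OCC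
F6 | step 12 | (2Z,4S,6E,10E)-4-(TBS-oxy)-2,6,10-trimethyl-12-(TES-oxy)dodeca-2,6,10-trien-1-ol | CC[Si](CC)(CC)OC/C=C(C)/CC/C=C(C)/C[C@H](O[Si](C)(C)C(C)(C)C)/C=C(C)\CO
F7 | step 12 | tert-butyl{[(2Z,4S,6E,10E)-1-chloro-2,6,10-trimethyl-12-(TES-oxy)dodeca-2,6,10-trien-4-yl]oxy}dimethylsilane | CC[Si](CC)(CC)OC/C=C(C)/CC/C=C(C)/C[C@H](O[Si](C)(C)C(C)(C)C)/C=C(C)\CCl
F8 | step 12 | (2E,6E,9S,10Z)-9-(TBS-oxy)-12-chloro-3,7,11-trimethyldodeca-2,6,10-trien-1-ol | OC/C=C(C)/CC/C=C(C)/C[C@H](O[Si](C)(C)C(C)(C)C)/C=C(C)\CCl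
F0 | step 14 | none | none
A1 | direct plan | (4R)-4-benzyl-3-[(2R,3S,5E)-7-(TBS-oxy)-3-hydroxy-5-methyl-2-(propan-2-yl)hept-5-enoyl]-1,3-oxazolidin-2-one | O=C(N1[C@H](Cc2ccccc2)COC1=O)[C@H](C(C)C)[C@@H](O)C/C(C)=C/CO[Si](C)(C)C(C)(C)C
A2 | direct plan | (2E,4S,5R,6S,8E)-10-(benzenesulfonyl)-1-bromo-4-(TBS-oxy)-2,8-dimethyl-5-(propan-2-yl)deca-2,8-dien-6-yl benzoate | BrC/C(C)=C/[C@H](O[Si](C)(C)C(C)(C)C)[C@H](C(C)C)[C@@H](OC(=O)c1ccccc1)C/C(C)=C/CS(=O)(=O)c1ccccc1
A3 | direct plan | (1S,3E,7E,9S,10R)-5-(benzenesulfonyl)-9-(TBS-oxy)-3,7-dimethyl-10-(propan-2-yl)cyclodeca-3,7-dien-1-yl benzoate (C5 epimers) | C/C1=C\[C@H](O[Si](C)(C)C(C)(C)C)[C@H](C(C)C)[C@@H](OC(=O)c2ccccc2)C/C(C)=C/C(S(=O)(=O)c2ccccc2)C1
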